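## Retrosynthetic overview

1. Aryl ether C–O bond: Mitsunobu coupling of intact umbelliferone with a primary alcohol; the acid is carried as its methyl ester.
2. Propanoate arm: two-carbon Wittig homologation and 1,4-reduction of a lactol, i.e. of a cis-fused γ-lactone whose carbonyl carbon becomes C-3 of the arm.
3. Key disconnection: that lactone from (2E,4E)-3,6-dimethylhepta-2,4,6-trien-1-ol and methyl methacrylate by a BINOL–Zn/Mg-templated Diels–Alder/lactonisation, which closes the cyclohexene and the lactone in one operation and sets all three stereocentres.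
4. Trienol from (E)-3-methylpent-2-en-4-yn-1-ol and 2-bromopropene (hydrozirconation/Pd coupling).
5. Ring order: cyclohexene and γ-lactone together (step 2); lactone opened (steps 3–4); coumarin bicycle brought in preformed (step 6).

Assumption: (R)-BINOL is taken to give the (3aS,6S,7aR) lactone; if the sense of induction proves opposite, (S)-BINOL is used and nothing else changes.

## Route

**Step 1**
Reactants: 1 (E)-3-methylpent-2-en-4-yn-1-ol; 2 2-bromopropene
Product: 4 (2E,4E)-3,6-dimethylhepta-2,4,6-trien-1-ol, via dienylzirconocene 3 (not isolated)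
Conditions: Cp2Zr(H)Cl (2.2 equiv), THF, 0 °C→rt, dark; then 2 (2 equiv), Pd(PPh3)4 (5 mol%), ZnCl2 (0.3 equiv), rt
Reagents that add atoms: 2-bromopropene (2), C=C(C)Br
Why: After the first Zr–H is consumed by the OH, syn-hydrozirconation of the terminal alkyne puts Zr on the terminal carbon and fixes the new 4E alkene, and Pd-catalysed Negishi-type alkenyl–alkenyl cross-coupling proceeds with retention to the (2E,4E)-triene.

**Step 2**
Reactants: 4 (2E,4E)-3,6-dimethylhepta-2,4,6-trien-1-ol; 5 methyl methacrylate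
Product: 7 (3aS,6S,7aR)-4,7a-dimethyl-6-(prop-1-en-2-yl)-3a,6,7,7a-tetrahydro-2-benzofuran-1(3H)-one, via cycloadduct hydroxy ester 6 (not isolated)
Conditions: (R)-BINOL (1.0 equiv, recovered), Me2Zn (1.0 equiv), MeMgBr (1.0 equiv), CH2Cl2, 0 °C; then 5 (5 equiv), rt, 48 h; aq NH4Cl/1 M HCl
Reagents that add atoms: methyl methacrylate (5), C=C(C)C(=O)OC
Why: Proposed new method: the dienol is held as its alkoxide on the chiral BINOLate Zn/Mg template while the neighbouring Mg activates the methacrylate carbonyl, so the [4+2] is effectively intramolecular; this forces reaction at the internal diene (not the terminal isopropenyl diene), overrides the intrinsic "para" preference so that the ester carbon bonds to the CH2O-bearing carbon and ends up cis to it (E,E-diene: isopropenyl and CH2O cis; CH3 exo, trans), lets BINOL choose the diene face and hence the absolute configuration, and the cis alkoxide then closes the γ-lactone in the same flask; the closest known reaction type is the Lewis-acid-templated (self-assembled) enantioselective Diels–Alder/lactonisation of 2,4-dienols with methyl acrylate.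

**Step 3**
Reactants: 7 (3aS,6S,7aR)-lactone
Product: 8 (3aS,6S,7aR)-4,7a-dimethyl-6-(prop-1-en-2-yl)-1,3,3a,6,7,7a-hexahydro-2-benzofuran-1-ol (both C-1 epimers)
Conditions: DIBAL-H (1.2 equiv), CH2Cl2, −78 °C; Rochelle salt
Reagents that add atoms: none
Why: DIBAL-H half-reduction of a lactone stops at the aluminium hemiacetal of this hindered α-quaternary carbonyl, giving the lactol on work-up; no existing stereocentre is α-acidic, and the new anomeric centre is destroyed in step 4.

**Step 4**
Reactants: 8 lactol; 9 methyl (triphenylphosphoranylidene)acetate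
Product: 11 methyl (2E)-3-[(1S,2S,5S)-2-(hydroxymethyl)-1,3-dimethyl-5-(prop-1-en-2-yl)cyclohex-3-en-1-yl]prop-2-enoate, via ring-opened hydroxy aldehyde 10 (not isolated)
Conditions: 9 (3 equiv), PhCO2H (0.2 equiv), toluene, 100 °C
Reagents that add atoms: methyl (triphenylphosphoranylidene)acetate (9), COC(=O)C=P(c1ccccc1)(c1ccccc1)c1ccccc1
Why: Wittig olefination of the lactol through its open hydroxy-aldehyde tautomer with a stabilised ylide gives the E-enoate; base-free, mildly acidic conditions suppress 5-exo oxa-Michael closure of the free alcohol, and the α-quaternary aldehyde cannot epimerise.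

**Step 5**
Reactants: 11 hydroxy enoate
Product: 12 methyl 3-[(1R,2R,5S)-2-(hydroxymethyl)-1,3-dimethyl-5-(prop-1-en-2-yl)cyclohex-3-en-1-yl]propanoate
Conditions: Mg turnings (10 equiv), MeOH, 0 °C→rt; aq NH4Cl
Reagents that add atoms: none
Why: Dissolving-metal (Mg/MeOH) conjugate reduction transfers electrons only to the conjugated ester, so the isopropenyl and ring alkenes are untouched and no stereocentre is created or disturbed.

**Step 6**
Reactants: 12 hydroxy ester; 13 umbelliferone (7-hydroxy-2H-chromen-2-one)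
Product: 14 methyl 3-[(1R,2R,5S)-1,3-dimethyl-2-{[(2-oxo-2H-chromen-7-yl)oxy]methyl}-5-(prop-1-en-2-yl)cyclohex-3-en-1-yl]propanoate
Conditions: 13 (1.3 equiv), PPh3 (1.5 equiv), DIAD (1.5 equiv, added last), THF, 0 °C→rt
Reagents that add atoms: umbelliferone (13), O=c1ccc2ccc(O)cc2o1
Why: Mitsunobu etherification: the acidic phenol (pKa about 7.8) protonates the betaine and displaces the oxyphosphonium at the primary, non-stereogenic CH2, leaving ester, alkenes and coumarin untouched.

**Step 7**
Reactants: 14 aryl ether methyl ester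
Product: 15 3-[(1R,2R,5S)-1,3-dimethyl-2-{[(2-oxo-2H-chromen-7-yl)oxy]methyl}-5-(prop-1-en-2-yl)cyclohex-3-en-1-yl]propanoic acid (target)
Conditions: LiOH·H2O (3 equiv), THF/H2O 3:1, 0 °C→rt; then 1 M HCl to pH 2
Reagents that add atoms: lithium hydroxide, [Li+].[OH-]
Why: Saponification (BAc2) of the unhindered methyl ester; any coumarin lactone opened to the Z-coumarinate re-closes on acidification, and no stereocentre is α to a carbonyl.

## Compound list

1 | (E)-3-methylpent-2-en-4-yn-1-ol | C#C/C(C)=C/CO | starting material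
2 | 2-bromopropene | C=C(C)Br | starting material
3 | (2E,4E)-dienylzirconocene chloride, O-bound as zirconocene chloride alkoxide (Cp drawn σ-bonded; not isolated) | Cl[Zr](C1C=CC=C1)(C1C=CC=C1)/C=C/C(C)=C/CO[Zr](Cl)(C1C=CC=C1)C1C=CC=C1 | intermediate
4 | (2E,4E)-3,6-dimethylhepta-2,4,6-trien-1-ol | C=C(C)/C=C/C(C)=C/CO | intermediate
5 | methyl methacrylate | C=C(C)C(=O)OC | starting material
6 | methyl (1R,2S,5S)-2-(hydroxymethyl)-1,3-dimethyl-5-(prop-1-en-2-yl)cyclohex-3-ene-1-carboxylate (as metal alkoxide; not isolated) | C=C(C)[C@@H]1C=C(C)[C@H](CO)[C@](C)(C(=O)OC)C1 | intermediate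
7 | (3aS,6S,7aR)-4,7a-dimethyl-6-(prop-1-en-2-yl)-3a,6,7,7a-tetrahydro-2-benzofuran-1(3H)-one (cis-fused; isopropenyl cis to the lactone ring) | C=C(C)[C@@H]1C=C(C)[C@H](CO2)[C@](C)(C2=O)C1 | intermediate
8 | (3aS,6S,7aR)-4,7a-dimethyl-6-(prop-1-en-2-yl)-1,3,3a,6,7,7a-hexahydro-2-benzofuran-1-ol (C-1 epimers) | C=C(C)[C@@H]1C=C(C)[C@H](CO2)[C@](C)(C2O)C1 | intermediate
9 | methyl (triphenylphosphoranylidene)acetate | COC(=O)C=P(c1ccccc1)(c1ccccc1)c1ccccc1 | starting material
10 | (1R,2S,5S)-2-(hydroxymethyl)-1,3-dimethyl-5-(prop-1-en-2-yl)cyclohex-3-ene-1-carbaldehyde (not isolated) | C=C(C)[C@@H]1C=C(C)[C@H](CO)[C@](C)(C=O)C1 | intermediate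
11 | methyl (2E)-3-[(1S,2S,5S)-2-(hydroxymethyl)-1,3-dimethyl-5-(prop-1-en-2-yl)cyclohex-3-en-1-yl]prop-2-enoate | C=C(C)[C@@H]1C=C(C)[C@H](CO)[C@](C)(/C=C/C(=O)OC)C1 | intermediate
12 | methyl 3-[(1R,2R,5S)-2-(hydroxymethyl)-1,3-dimethyl-5-(prop-1-en-2-yl)cyclohex-3-en-1-yl]propanoate | C=C(C)[C@@H]1C=C(C)[C@H](CO)[C@](C)(CCC(=O)OC)C1 | intermediate
13 | umbelliferone (7-hydroxy-2H-chromen-2-one) | O=c1ccc2ccc(O)cc2o1 | starting material
14 | methyl 3-[(1R,2R,5S)-1,3-dimethyl-2-{[(2-oxo-2H-chromen-7-yl)oxy]methyl}-5-(prop-1-en-2-yl)cyclohex-3-en-1-yl]propanoate | C=C(C)[C@@H]1C=C(C)[C@H](COc2ccc3ccc(=O)oc3c2)[C@](C)(CCC(=O)OC)C1 | intermediate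
15 | 3-[(1R,2R,5S)-1,3-dimethyl-2-{[(2-oxo-2H-chromen-7-yl)oxy]methyl}-5-(prop-1-en-2-yl)cyclohex-3-en-1-yl]propanoic acid | C=C(C)[C@@H]1C=C(C)[C@H](COc2ccc3ccc(=O)oc3c2)[C@](C)(CCC(=O)O)C1 | target

## Step count and risks

Total step count: 7. Longest linear sequence: 7 (1 → 15).

The three steps most likely to fail:

**Step 2** (reactivity of the α-methyl dienophile on the template, site and regiocontrol on the triene, ee). The fallback sets out from 4 and comes back at 7. The same BINOL–Zn/Mg-templated cycloaddition is run with methyl acrylate, the dienophile for which this template chemistry is established. The cycloadduct methyl (1R,2R,5S)-2-(hydroxymethyl)-3-methyl-5-(prop-1-en-2-yl)cyclohex-3-ene-1-carboxylate F1 lactonises in the flask to (3aR,6S,7aR)-4-methyl-6-(prop-1-en-2-yl)-3a,6,7,7a-tetrahydro-2-benzofuran-1(3H)-one F2. The quaternary methyl is then installed by enolate alkylation (LDA, THF, −78 °C; MeI). Alkylation can only occur on the convex face, at the position of the ring-fusion H and anti to the isopropenyl group, so the cis-fused lactone 7 results with the same configuration.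

**Step 4** (Wittig on a masked, α-quaternary aldehyde; possible oxa-Michael closure). The fallback sets out from 8 and comes back at 12, bypassing 11 and step 5. It is an organocatalytic reductive alkylation of Meldrum's acid (Meldrum's acid, Hantzsch ester, L-proline cat., EtOH, rt). Knoevenagel condensation of the open form 10 gives 5-{[(1S,2S,5S)-2-(hydroxymethyl)-1,3-dimethyl-5-(prop-1-en-2-yl)cyclohex-3-en-1-yl]methylidene}-2,2-dimethyl-1,3-dioxane-4,6-dione F3. The Hantzsch ester reduces only this highly electrophilic alkylidene, giving 5-{[(1S,2R,5S)-2-(hydroxymethyl)-1,3-dimethyl-5-(prop-1-en-2-yl)cyclohex-3-en-1-yl]methyl}-2,2-dimethyl-1,3-dioxane-4,6-dione F4. Heating F4 in MeOH/pyridine opens the dioxanedione to 2-{[(1S,2R,5S)-2-(hydroxymethyl)-1,3-dimethyl-5-(prop-1-en-2-yl)cyclohex-3-en-1-yl]methyl}-3-methoxy-3-oxopropanoic acid F5, which decarboxylates on continued heating to 12.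

**Step 6** (Mitsunobu at a β-branched primary alcohol flanked by a quaternary carbon). The fallback sets out from 12 and comes back at 14. The alcohol is converted (PPh3, I2, imidazole, toluene/MeCN, 60 °C) into methyl 3-[(1R,2R,5S)-2-(iodomethyl)-1,3-dimethyl-5-(prop-1-en-2-yl)cyclohex-3-en-1-yl]propanoate F6. F6 then alkylates caesium umbelliferonate (13, Cs2CO3, DMF, 60 °C) in a Williamson ether synthesis, which tolerates the heating that a Mitsunobu betaine does not.

## Further compounds

F1 | step 2 | methyl (1R,2R,5S)-2-(hydroxymethyl)-3-methyl-5-(prop-1-en-2-yl)cyclohex-3-ene-1-carboxylate (not isolated) | C=C(C)[C@@H]1C=C(C)[C@H](CO)[C@H](C(=O)OC)C1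
F2 | step 2 | (3aR,6S,7aR)-4-methyl-6-(prop-1-en-2-yl)-3a,6,7,7a-tetrahydro-2-benzofuran-1(3H)-one | C=C(C)[C@@H]1C=C(C)[C@H](CO2)[C@H](C2=O)C1
F3 | step 4 | 5-{[(1S,2S,5S)-2-(hydroxymethyl)-1,3-dimethyl-5-(prop-1-en-2-yl)cyclohex-3-en-1-yl]methylidene}-2,2-dimethyl-1,3-dioxane-4,6-dione (not isolated) | C=C(C)[C@@H]1C=C(C)[C@H](CO)[C@](C)(C=C2C(=O)OC(C)(C)OC2=O)C1
F4 | step 4 | 5-{[(1S,2R,5S)-2-(hydroxymethyl)-1,3-dimethyl-5-(prop-1-en-2-yl)cyclohex-3-en-1-yl]methyl}-2,2-dimethyl-1,3-dioxane-4,6-dione | C=C(C)[C@@H]1C=C(C)[C@H](CO)[C@](C)(CC2C(=O)OC(C)(C)OC2=O)C1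
F5 | step 4 | 2-{[(1S,2R,5S)-2-(hydroxymethyl)-1,3-dimethyl-5-(prop-1-en-2-yl)cyclohex-3-en-1-yl]methyl}-3-methoxy-3-oxopropanoic acid (not isolated) | C=C(C)[C@@H]1C=C(C)[C@H](CO)[C@](C)(CC(C(=O)O)C(=O)OC)C1
F6 | step 6 | methyl 3-[(1R,2R,5S)-2-(iodomethyl)-1,3-dimethyl-5-(prop-1-en-2-yl)cyclohex-3-en-1-yl]propanoate | C=C(C)[C@@H]1C=C(C)[C@H](CI)[C@](C)(CCC(=O)OC)C1
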